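**Plan**

1. Numbering used throughout: C1 quaternary C–CH3, C2/C3 ring CH2, C4 C(OH)iPr, C5 ring-fusion CH, C6 CH–O-aroyl, C7 CH2, C8(CH3)=C9, C10 C=O; the cyclopentane is C1–C5, the cycloheptenone C1, C5–C10.
2. Retrosynthesis: the aroyl C–O bond at C6 and the C8=C9 unsaturation go first; then the ring bonds C1–C5 and C8–C9 are cut together, because the seven-ring ketone C10 with its neighbours C1 and C9 is an oxyallyl unit, C5–C6(O)–C7–C8 is a 2-oxygenated diene, and the cyclopentane carbons C2–C3–C4 are the three-atom tether between them.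
3. The open chain is cut at C9–C10 (chloromethyl carbenoid on a Weinreb amide), C1–C10 (one-carbon Wittig homologation) and C6–C7 (alkenylchromium addition), leading back to the ozonolysis product of (S)-terpinen-4-ol.
4. Forward: the chain is built linearly (steps 1–9), cyclopentane and cycloheptenone close together in step 10, then C6 reduction, acylation and C8=C9 dehydrogenation finish the molecule.
5. Stereochemistry: C4 comes from (S)-terpinen-4-ol; C5 and C1 are relayed from C4 in the cycloaddition; C6 is set by hydride delivery from the C4 hydroxyl; C8 ends as sp2.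

Key step: step 10

Remark: (S)-(+)-terpinen-4-ol is assumed to be available enantiopure, as it is the only source of absolute configuration; the C4 descriptor changes from S to R along the chain only through CIP priorities, no inversion occurs.

**Step 1**
Reactants: 1 (S)-terpinen-4-ol
Product: 2 (S)-terpinen-4-ol triethylsilyl ether
Conditions: TESOTf, 2,6-lutidine, CH2Cl2, 0 °C → rt
Reagents that add atoms: triethylsilyl trifluoromethanesulfonate, CC[Si](CC)(CC)OS(=O)(=O)C(F)(F)F
Why: Silyl triflate/2,6-lutidine silylation is the standard way to cap a hindered tertiary alcohol and leaves the stereocentre untouched.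

**Step 2**
Reactants: 2 (S)-terpinen-4-ol triethylsilyl ether
Product: 3 (S)-3-isopropyl-6-oxo-3-(triethylsilyloxy)heptanal
Conditions: O3, CH2Cl2, −78 °C; then PPh3, −78 °C → rt
Reagents that add atoms: ozone, [O-][O+]=O
Why: Ozonolysis with reductive work-up (Criegee mechanism) cleaves the only alkene into the C1 methyl ketone and the C6 aldehyde without affecting C4.

**Step 3**
Reactants: 3 (S)-3-isopropyl-6-oxo-3-(triethylsilyloxy)heptanal; 4 (E)-1-bromoprop-1-ene
Product: 5 (5S,8E)-7-hydroxy-5-isopropyl-5-(triethylsilyloxy)dec-8-en-2-one (both C7 epimers)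
Conditions: CrCl2 (4 equiv), NiCl2 (2 mol %), DMF, rt
Reagents that add atoms: none
Why: The Nozaki–Hiyama–Kishi alkenylchromium addition is selective for aldehydes over ketones and retains the E geometry of the halide, while the unselective new carbinol centre is removed by oxidation in step 6.

**Step 4**
Reactants: 5 (5S,8E)-7-hydroxy-5-isopropyl-5-(triethylsilyloxy)dec-8-en-2-one
Product: 6 7-O-trimethylsilyl ether of 5
Conditions: TMSCl, imidazole, CH2Cl2, 0 °C
Reagents that add atoms: chlorotrimethylsilane, C[Si](C)(C)Cl
Why: Routine silylation masks the secondary hydroxyl so that no alkoxide is present in the basic Wittig step to pull the triethylsilyl group off the tertiary oxygen by O→O silyl migration.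

**Step 5**
Reactants: 6 7-O-trimethylsilyl ether of 5
Product: 8 (5S,8E)-7-hydroxy-5-isopropyl-2-methyl-5-(triethylsilyloxy)dec-8-enal (C2 and C7 epimers), via methyl enol ether 7 (not isolated)
Conditions: Ph3P(CH2OMe)Cl, KHMDS, THF, 0 °C → rt; then 1 M HCl, THF, 0 °C
Reagents that add atoms: (methoxymethyl)triphenylphosphonium chloride, COC[P+](c1ccccc1)(c1ccccc1)c1ccccc1.[Cl-]; water, O
Why: Wittig methoxymethylenation followed by acid hydrolysis of the enol ether is the standard one-carbon homologation of a ketone to the α-branched aldehyde, the same acid removing the labile TMS ether but not the hindered tertiary TES ether, and the new C1 centre (a mixture) is later erased in the planar cation.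

**Step 6**
Reactants: 8 (5S,8E)-7-hydroxy-5-isopropyl-2-methyl-5-(triethylsilyloxy)dec-8-enal
Product: 9 (5S,8E)-5-isopropyl-2-methyl-7-oxo-5-(triethylsilyloxy)dec-8-enoic acid (C2 epimers)
Conditions: PDC, DMF, rt
Reagents that add atoms: pyridinium dichromate, [O-][Cr](=O)(=O)O[Cr](=O)(=O)[O-].c1cc[nH+]cc1.c1cc[nH+]cc1
Why: PDC in DMF oxidises non-conjugated aldehydes to carboxylic acids and allylic alcohols to enones, so both required oxidation levels should be reached in one chromium(VI) oxidation.

**Step 7**
Reactants: 9 (5S,8E)-5-isopropyl-2-methyl-7-oxo-5-(triethylsilyloxy)dec-8-enoic acid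
Product: 10 N-methoxy-N-methylamide of 9
Conditions: MeNH(OMe)·HCl, EDC·HCl, HOBt, iPr2NEt, CH2Cl2, 0 °C
Reagents that add atoms: N,O-dimethylhydroxylamine hydrochloride, CNOC.Cl
Why: Carbodiimide coupling to the Weinreb amide is routine and is run cold so that acylation outruns any aza-Michael addition to the β-methyl enone.

**Step 8**
Reactants: 10 N-methoxy-N-methylamide of 9
Product: 11 (5R,6Z,8E)-7-(tert-butyldimethylsilyloxy)-5-isopropyl-N-methoxy-N,2-dimethyl-5-(triethylsilyloxy)deca-6,8-dienamide (C2 epimers)
Conditions: LiHMDS, THF, −78 °C; then TBSOTf, −78 °C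
Reagents that add atoms: tert-butyldimethylsilyl trifluoromethanesulfonate, CC(C)(C)[Si](C)(C)OS(=O)(=O)C(F)(F)F
Why: Kinetic α′-deprotonation of the (E)-enone by a lithium amide gives the cross-conjugated enolate (the amide α-hydrogen is far less acidic), and O-silylation gives the 2-siloxydiene with the bulky C4 group cis to oxygen (Z) because the other geometry would eclipse C4 with the propenyl group.

**Step 9**
Reactants: 11 (5R,6Z,8E)-7-(tert-butyldimethylsilyloxy)-5-isopropyl-N-methoxy-N,2-dimethyl-5-(triethylsilyloxy)deca-6,8-dienamide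
Product: 12 (6R,7Z,9E)-8-(tert-butyldimethylsilyloxy)-1-chloro-6-isopropyl-3-methyl-6-(triethylsilyloxy)undeca-7,9-dien-2-one (C3 epimers), i.e. ClCH2–C10(=O)–C1H(CH3)–C2H2–C3H2–C4(OTES)(iPr)–C5H=C6(OTBS)–C7H=C8H–CH3
Conditions: ICH2Cl, MeLi·LiBr (slow addition), THF, −78 °C; then pH 7 aq. NH4Cl, −78 °C → rt
Reagents that add atoms: chloroiodomethane, ClCI
Why: Chloromethyllithium generated by iodine–lithium exchange in the presence of the substrate (Barbier mode) adds once to the Weinreb amide, whose chelated tetrahedral adduct releases the α-chloroketone only on quench, under conditions too cold and non-acidic to harm the silyl dienol ether.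

**Step 10**
Reactants: 12 (6R,7Z,9E)-8-(tert-butyldimethylsilyloxy)-1-chloro-6-isopropyl-3-methyl-6-(triethylsilyloxy)undeca-7,9-dien-2-one
Product: 14 (1S,4R,5S)-hydroazulen-10-one with C6=C7 tert-butyldimethylsilyl enol ether and C4 triethylsilyl ether (C8 epimers), via oxyallyl cation 13 (not isolated)
Conditions: iPr2NEt, CF3CH2OH/Et2O (1:1), 0 °C → rt
Reagents that add atoms: none
Why: The hindered amine enolises 12 toward C1 and chloride leaves in the ionising fluoro-alcohol to give oxyallyl cation 13 (C1–C10–C9), whose disubstituted terminus C1 is attacked by the enol-ether carbon C5 of the tethered siloxydiene while C9 bonds to C8, in one asynchronous event or through a short-lived siloxyallyl cation/enolate pair. The closest known reaction is the intramolecular (4+3) cycloaddition of α-halo-ketone-derived oxyallyl cations with dienes tethered at the α′ carbon in amine/trifluoroethanol, which gives 5,7-fused ketones. The cyclopentane closes in the fused mode through the C1–C5 bond across the three-atom tether C2–C3–C4, and the cycloheptenone closes by joining the three cation carbons C9–C10–C1 to the diene termini C8 and C5, leaving C6=C7 as the silyl enol ether. C5 is set by the diene face, because allylic strain with the (Z)-OTBS group should hold the C4–O bond in the diene plane and the isopropyl group anti to the tether, so the cation reaches only the face that makes C6 cis to the C4 oxygen; C1 is set by the extended approach (C10 turned away from C6), which places the C1 methyl cis to the C4 oxygen and makes the ring fusion trans; C8 forms unselectively and becomes sp2 in step 15. The selectivity the step needs is the C1/C4 relationship, which cannot be corrected later (C5 can, once C6 is a ketone), and it rests on the C4 stereocentre acting through this conformational lock together with the expected preference of a polar, carbon-first bond formation for the extended arrangement that keeps the solvated oxyallyl oxygen clear of the C6 silyloxy group; regiochemistry is fixed because a three-atom tether can deliver C1 only to C5.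

**Step 11**
Reactants: 14 (1S,4R,5S)-hydroazulen-10-one silyl enol ether
Product: 15 (1S,4R,5R)-4-hydroxy-4-isopropyl-1,8-dimethylhydroazulene-6,10-dione (C8 epimers)
Conditions: 48% aq. HF, MeCN, 0 °C → rt
Reagents that add atoms: none
Why: Acidic fluoride desilylation cleaves the enol ether to the C6 ketone and the tertiary TES ether in one operation without base (so no retro-aldol of the tertiary aldol), and C5, now α to the ketone, should stay in or equilibrate to the trans-fused form in which C6 is anti to isopropyl and hydrogen-bonded to the C4 hydroxyl.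

**Step 12**
Reactants: 15 (1S,4R,5R)-4-hydroxy-4-isopropyl-1,8-dimethylhydroazulene-6,10-dione
Product: 16 (1S,4R,5S,6S)-4,6-dihydroxy-4-isopropyl-1,8-dimethylhydroazulen-10-one (C8 epimers)
Conditions: Me4NBH(OAc)3, MeCN/AcOH (1:1), −20 °C → 0 °C
Reagents that add atoms: none
Why: In the Evans–Saksena reduction the borohydride exchanges onto the C4 hydroxyl and delivers hydride intramolecularly through a six-membered transition state to the C6 face it can reach in the trans-fused frame, which should give the 4,6-anti diol (6S), while the neopentylic C10 ketone has no hydroxyl placed to direct its reduction.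

**Step 13**
Reactants: 16 (1S,4R,5S,6S)-4,6-dihydroxy-4-isopropyl-1,8-dimethylhydroazulen-10-one; 17 3,4,5-trimethoxybenzoyl chloride
Product: 18 C6 3,4,5-trimethoxybenzoate of 16
Conditions: DMAP, Et3N, CH2Cl2, 0 °C → rt
Reagents that add atoms: none
Why: DMAP-catalysed acylation with the acid chloride esterifies the secondary C6 alcohol and leaves the tertiary C4 alcohol free.

**Step 14**
Reactants: 18 C6 3,4,5-trimethoxybenzoate of 16
Product: 19 C10 trimethylsilyl enol ether (C9=C10) and C4 trimethylsilyl ether of 18
Conditions: TMSOTf, Et3N, CH2Cl2, 0 °C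
Reagents that add atoms: trimethylsilyl trifluoromethanesulfonate, C[Si](C)(C)OS(=O)(=O)C(F)(F)F
Why: Soft enolisation with silyl triflate and amine can only go toward C9 because C1 is quaternary, so a single silyl enol ether forms, the tertiary alcohol being silylated in passing.

**Step 15**
Reactants: 19 C10 trimethylsilyl enol ether and C4 trimethylsilyl ether of 18
Product: 21 target CNP0218356.1, via C4 trimethylsilyl ether 20 (not isolated)
Conditions: Pd(OAc)2, MeCN, rt; then 0.5 M HCl, THF, 0 °C
Reagents that add atoms: none
Why: In the Saegusa–Ito oxidation Pd(II) converts the enol silane into an α-palladated ketone and β-hydride elimination of the only β-hydrogen (C8–H) installs the C8=C9 double bond, erasing the unresolved C8 centre, after which dilute acid cleaves the labile tertiary TMS ether.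

**Compound list**

1 | (S)-terpinen-4-ol | CC1=CC[C@](O)(C(C)C)CC1 | starting material
2 | (S)-terpinen-4-ol triethylsilyl ether | CC1=CC[C@](O[Si](CC)(CC)CC)(C(C)C)CC1 | intermediate
3 | (S)-3-isopropyl-6-oxo-3-(triethylsilyloxy)heptanal | O=CC[C@](O[Si](CC)(CC)CC)(C(C)C)CCC(C)=O | intermediate
4 | (E)-1-bromoprop-1-ene | C/C=C/Br | starting material
5 | (5S,8E)-7-hydroxy-5-isopropyl-5-(triethylsilyloxy)dec-8-en-2-one, C7 epimers | C/C=C/C(O)C[C@](O[Si](CC)(CC)CC)(C(C)C)CCC(C)=O | intermediate
6 | 7-O-trimethylsilyl ether of 5 | C/C=C/C(O[Si](C)(C)C)C[C@](O[Si](CC)(CC)CC)(C(C)C)CCC(C)=O | intermediate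
7 | methyl enol ether from 6 (1-methoxy-2-methylalkene, E/Z mixture; formed in situ) | C/C=C/C(O[Si](C)(C)C)C[C@](O[Si](CC)(CC)CC)(C(C)C)CCC(C)=COC | intermediate
8 | (5S,8E)-7-hydroxy-5-isopropyl-2-methyl-5-(triethylsilyloxy)dec-8-enal, C2 and C7 epimers | C/C=C/C(O)C[C@](O[Si](CC)(CC)CC)(C(C)C)CCC(C)C=O | intermediate
9 | (5S,8E)-5-isopropyl-2-methyl-7-oxo-5-(triethylsilyloxy)dec-8-enoic acid, C2 epimers | C/C=C/C(=O)C[C@](O[Si](CC)(CC)CC)(C(C)C)CCC(C)C(=O)O | intermediate
10 | N-methoxy-N-methylamide of 9 | C/C=C/C(=O)C[C@](O[Si](CC)(CC)CC)(C(C)C)CCC(C)C(=O)N(C)OC | intermediate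
11 | (5R,6Z,8E)-7-(tert-butyldimethylsilyloxy)-5-isopropyl-N-methoxy-N,2-dimethyl-5-(triethylsilyloxy)deca-6,8-dienamide, C2 epimers | CON(C)C(=O)C(C)CC[C@@](O[Si](CC)(CC)CC)(C(C)C)/C=C(\O[Si](C)(C)C(C)(C)C)/C=C/C | intermediate
12 | (6R,7Z,9E)-8-(tert-butyldimethylsilyloxy)-1-chloro-6-isopropyl-3-methyl-6-(triethylsilyloxy)undeca-7,9-dien-2-one, C3 epimers (cycloaddition precursor) | ClCC(=O)C(C)CC[C@@](O[Si](CC)(CC)CC)(C(C)C)/C=C(\O[Si](C)(C)C(C)(C)C)/C=C/C | intermediate
13 | oxyallyl cation (C1–C10–C9) from 12, drawn as zwitterion (formed in situ) | C=C([O-])[C+](C)CC[C@@](O[Si](CC)(CC)CC)(C(C)C)/C=C(\O[Si](C)(C)C(C)(C)C)/C=C/C | intermediate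
14 | (1S,4R,5S)-hydroazulen-10-one, C6=C7 TBS enol ether, C4 OTES, 1,8-dimethyl, 4-isopropyl, C8 epimers (cycloadduct) | CC(C)(C)[Si](C)(C)OC1=CC(C)CC(=O)[C@@]2(C)CC[C@@](O[Si](CC)(CC)CC)(C(C)C)[C@H]12 | intermediate
15 | (1S,4R,5R)-4-hydroxy-4-isopropyl-1,8-dimethylhydroazulene-6,10-dione, trans-fused, C8 epimers | O=C1CC(C)CC(=O)[C@@]2(C)CC[C@@](O)(C(C)C)[C@H]12 | intermediate
16 | (1S,4R,5S,6S)-4,6-dihydroxy-4-isopropyl-1,8-dimethylhydroazulen-10-one, C8 epimers | O[C@H]1CC(C)CC(=O)[C@@]2(C)CC[C@@](O)(C(C)C)[C@H]12 | intermediate
17 | 3,4,5-trimethoxybenzoyl chloride | COc1cc(cc(OC)c1OC)C(Cl)=O | starting material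
18 | C6 3,4,5-trimethoxybenzoate of 16, C8 epimers | COc1cc(C(=O)O[C@H]2CC(C)CC(=O)[C@@]3(C)CC[C@@](O)(C(C)C)[C@H]23)cc(OC)c1OC | intermediate
19 | C10 TMS enol ether (C9=C10) and C4 TMS ether of 18, C8 epimers | COc1cc(C(=O)O[C@H]2CC(C)C=C(O[Si](C)(C)C)[C@@]3(C)CC[C@@](O[Si](C)(C)C)(C(C)C)[C@H]23)cc(OC)c1OC | intermediate
20 | C4 trimethylsilyl ether of the target (formed in situ) | COc1cc(C(=O)O[C@H]2CC(C)=CC(=O)[C@@]3(C)CC[C@@](O[Si](C)(C)C)(C(C)C)[C@H]23)cc(OC)c1OC | intermediate
21 | CNP0218356.1, (1S,4R,5S,6S) in the plan numbering | COc1cc(C(=O)O[C@H]2CC(C)=CC(=O)[C@@]3(C)CC[C@@](O)(C(C)C)[C@H]23)cc(OC)c1OC | target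

Total step count: 15
Longest linear sequence: 15 steps (1 → 21)

**Steps most likely to fail**

Step 10. Facial control may leak: if both rotamers about C4–C5 react, or the compact approach competes with the extended one, the cation bonds so that the C1 methyl ends trans to the C4 oxygen, an error that cannot be repaired. Solvent capture or Favorskii collapse of the cation may also compete with ring closure. The fallback fixes the diene face covalently by tying the C4 oxygen to the C6 enol oxygen. It sets out from 10: HF·pyridine in THF removes the triethylsilyl group to give the β-hydroxy enone amide F1. Di-tert-butylsilyl bis(triflate) with 2,6-lutidine then closes the cyclic di-tert-butylsilylene dienol ether F2, a 4H-1,3,2-dioxasiline whose enol geometry is necessarily Z. Chloromethyllithium as in step 9 gives the chloromethyl ketone F3, and the conditions of step 10 should give the silylene-bridged cycloadduct F4, in which the bridge forces C6 cis to the C4 oxygen. Aqueous HF in MeCN cleaves the silylene, and the route is rejoined at 15.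

Step 12. Intramolecular hydride delivery may be slow, because the tertiary alcohol exchanges onto boron reluctantly and the isopropyl group is pushed axial in the delivery chair. External hydride would then attack the open face and give the C6 epimer, or the reduction would stall. The fallback accepts the external-hydride outcome and corrects it by inversion. It sets out from 15: L-Selectride in THF at −78 °C should attack the less hindered C6 ketone from the face remote from the angular methyl to give the C6-epimeric diol F5. Mitsunobu esterification (PPh3, DIAD, 3,4,5-trimethoxybenzoic acid, toluene) then inverts C6 and installs the ester in the same operation, rejoining the route at 18.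

Step 15. Palladation of the neopentylic enol silane may be outrun by protodesilylation back to the ketone, or β-hydride elimination toward the tertiary C8–H may be sluggish. The fallback replaces the palladium chemistry by a selenoxide syn-elimination. It sets out from 19: PhSeCl in CH2Cl2 at −78 °C selenenylates the enol silane at C9 to give the α-phenylselanyl ketone F6. Oxidation with H2O2/pyridine at 0 °C forms the selenoxide, which eliminates toward C8–H. The route is rejoined at 20, and the acid treatment of step 15 then gives 21.

**Further compounds**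

F1 | step 10 | (5S,8E)-5-hydroxy-5-isopropyl-N-methoxy-N,2-dimethyl-7-oxodec-8-enamide | C/C=C/C(=O)C[C@](O)(C(C)C)CCC(C)C(=O)N(C)OC
F2 | step 10 | cyclic di-tert-butylsilylene dienol ether (4H-1,3,2-dioxasiline bridging O4 and O6) of F1 | CON(C)C(=O)C(C)CC[C@@]1(C(C)C)C=C(/C=C/C)O[Si](C(C)(C)C)(C(C)(C)C)O1
F3 | step 10 | chloromethyl ketone from F2 | ClCC(=O)C(C)CC[C@@]1(C(C)C)C=C(/C=C/C)O[Si](C(C)(C)C)(C(C)(C)C)O1
F4 | step 10 | silylene-bridged cycloadduct (O4–Si–O6 on the hydroazulen-10-one, C6=C7 enol ether) | CC1CC(=O)[C@@]2(C)CC[C@]3(C(C)C)O[Si](C(C)(C)C)(C(C)(C)C)OC(=C1)[C@H]23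
F5 | step 12 | C6 epimer of 16 (6R diol) | O[C@@H]1CC(C)CC(=O)[C@@]2(C)CC[C@@](O)(C(C)C)[C@H]12
F6 | step 15 | C9 phenylselanyl ketone (C4 OTMS, C6 trimethoxybenzoate) | COc1cc(C(=O)O[C@H]2CC(C)C([Se]c4ccccc4)C(=O)[C@@]3(C)CC[C@@](O[Si](C)(C)C)(C(C)C)[C@H]23)cc(OC)c1OC
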